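## The problem

Ring carbons are numbered C1 (carbinol carrying the angelate), C2 (isovalerate), C3 (free hydroxyl), C4 (CMe2), C5 and C6 (cyclobutane CH), C7 (C=O), C8=C9(CH3), C10 (cyclobutane CH) and C11 (quaternary, CH3).

- **Ring system.** The core is a cyclobutane (C5, C6, C10, C11) with both diagonals bridged. C6 and C10 are joined by the enone chain C7–C8–C9 on one face (a bicyclo[3.1.1]heptenone). C5 and C11 are joined by C4–C3–C2–C1 on the opposite face, which closes the seven-membered ring. C4 and C11 are quaternary, so both bonds from the cyclobutane into the seven-membered ring are neopentyl-type.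
- **Cage stereocentres.** C5, C6, C10 and C11 are locked to each other by the ring fusion, so only their common absolute sense must be chosen.
- **Carbinol stereocentres.** C1–O is anti to the cis pair C2–O/C3–O. Seen from C1–C3 the cage is nearly mirror-symmetric, because its only asymmetry (C7=O against C9) lies on the far face. The cage therefore cannot direct the first carbinol centre; a reagent must. After that C1 can direct C2 (anti) and C2 can direct C3 (syn).
- **Carrier of absolute configuration.** C9 is trigonal in the target, so a C9 methyl stereocentre from the chiral pool can set the cage and be erased at the end.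
- **Fragile groups.** The angelate isomerises to the tiglate with acyl chlorides, nucleophilic catalysts or base. Esters next to a free hydroxyl migrate. C1 is a cyclobutylcarbinyl position, so cationic chemistry there risks ring expansion. β-Oxygenated ketone intermediates eliminate. Bicyclobutane and ketal intermediates do not survive acid.
- **Enabling feature.** C5 and C11 are 1,3-related cyclobutane carbons, and the bonds C4–C5 and C11–C1 both leave the ring anti to the C7–C9 bridge. That is where the central bond of a tricyclo[4.1.0.0(2,7)]heptane lies, with C6 and C10 as its wing carbons. C4 (tertiary, α to C3=O) is a natural electrophilic radical and C1 (β to the same carbonyl) a natural radical acceptor.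

## Retrosynthesis

**Esters and enone last.** Target 30 is cut at the C2–O acyl bond to enone diol 29. The C2 hydroxyl is the only unhindered one (C3–OH is next to CMe2), so it can be acylated last. The C8=C9 double bond of 29 is cut back to saturated ketone 26, because the enone would not survive the hydride and enolate steps of the seven-membered ring. Ketone 26 comes from 25 by hydrolysis of two ketals, and 25 from alcohol 24 by angeloylation. The angelate is put on when C1–OH is the only free hydroxyl, so neither regiochemistry nor acyl migration is at stake.

**The three oxygens.** Acetonide 23, diol 22 and hydroxy ketone 21 go back to ketone 18 by cutting C3–H (hydride) and C2–O (enol ether oxidation). C4 is quaternary, so the ketone enolises only toward C2. The C1–O bond of 17/18 is cut to enone 15 by conjugate borylation–oxidation. This was preferred to carrying a C1 alkoxy group through the ring-forming step, since the cage cannot bias a new C1 centre there and both epimers would form; an enantioselective catalyst reads the two faces of the enone directly.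

**Key disconnection.** Enone 15 is cut at C4–C5 and C11–C1 into bicyclobutane 11 and bromo enone 14. The neighbouring cuts (C2–C3 by pinacol coupling, C1–C2 by metathesis) leave both hindered bonds to the cyclobutane still to be made one at a time. This cut removes the seven-membered ring and both quaternary-flanked bonds at once, and leaves an eleven-carbon strained hydrocarbon ketal and a six-carbon partner. The forward reaction must do four things:
- place the C4 radical on C5, not on C11;
- bring it in on the exo face, where the central bond was;
- close the C11 radical 7-endo onto C1;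
- end without a hydrogen donor, through loss of a stannyl radical from C1, which also leaves C1 trigonal.

**Bicyclobutane.** Compound 11 is cut at C5–C10 (carbenoid C–H insertion) to dibromocyclopropane 10. That is cut at C5–C6 and C5–C11 to ketal 8 and bromoform 9, and 8 to (S)-enone 7. The ketal blocks insertion on the C7 side and keeps base and organolithium away from the carbonyl. The C9 methyl is placed cis to the new cyclopropane. It then sits over the C5 bridge, whose endo substituent in all later compounds is only hydrogen, and the C9–H is turned away from the carbenoid.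

**Chiral pool.** Enone 7 is cut at its C11 methyl and transposed carbonyl to tertiary alcohol 6 and (R)-5-methylcyclohexenone 5. Enone 5 is the known degradation product of (R)-pulegone 1 through epoxide 2 and thio ketone 3. The transposition makes the methyl stereocentre (S) in 7, which is the series needed for the cis carbene adduct.

**Partner.** Compound 14 is cut at the acyl–vinyl bond to acid bromide 12 and distannane 13; one ipso-acylation gives it.

## Roads not taken

**Alternative 1:** The cut is C5–C6 and C10–C11, back to an eleven-membered humulane-type ring with a tertiary allylic alcohol at C9. BF3·OEt2 would ionise it; the C6=C11 alkene would attack C5 and the C11 cation would be caught by C10 with loss of H8, giving tricyclic alkene A1.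
- Merits: one step makes the six-membered ring and the cyclobutane, every carbon is in place beforehand, and the transannular geometry places both cyclobutane bonds without a facial choice. In step count and in that respect it is better than the chosen plan.
- Weak points: closing a cyclobutane by alkene capture of a tertiary cation competes with proton loss, hydride shifts and other ring sizes; the conformation of a triply oxygenated eleven-membered ring must be right; the absolute configuration must come from an asymmetric oxygenation of an achiral ring; C7 must still be oxidised next to other allylic positions.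
- Against it the chosen plan sets a chiral-pool source of absolute configuration, no cation near the cyclobutylcarbinyl C1, and a stepwise fallback from the same intermediate.

**Alternative 2:** The cut is C2–C3. SmI2 (divalent samarium) would couple aldehydes on C1 and on C4, closing the seven-membered ring and giving tricyclic cis-diol A2.
- Merits: pinacol closure is a known reaction type, it delivers the cis-diol in the ring-forming step (saving two steps of the chosen route), and the C1 centre can be set in an open-chain piece. In precedent for the ring closure it is better.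
- Weak points: the dialdehyde still needs both side chains on the exo face of C5 and C11, which is exactly the pair of bonds the chosen key step makes, so the hard problem is moved, not solved; an α-alkoxy aldehyde is prone to reductive C–O cleavage by SmI2.
- The chosen plan makes the two hindered bonds and the ring in one operation, but by an untested facial course.

**Alternative 3:** The cut is C6–C11, formed by a 1,2-shift. Diazotisation (NaNO2, acetic acid) of a longibornane-type amino alcohol would contract a five-membered ring to the cyclobutane and release the C7 ketone, giving protected enone A3.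
- Merits: deaminative ring contraction is stereospecific, no bond is made on the exo face of a bicyclobutane, and the enone appears directly. In the certainty of the stereochemical course of its key step it is better.
- Weak points: the bridged precursor is at least as complex as the target and takes many steps; diazonium ions in strained polycycles also give hydride shifts, elimination and the other migration; contraction to a four-membered ring runs against strain.
- The chosen plan reaches its key-step precursor in eight steps from pulegone.

Key step: step 10

Assumption: the copper–bisphosphine catalyst of step 11 is taken to read this mirror-like cycloheptenone as it reads simple cycloalkenones, with (R,R)-QuinoxP* delivering boron to the Re face of C1 (C11 > C2 > H); if the sense is the reverse, the commercial (S,S) antipode is used.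

## Route

Step 1
Reactants: 1 (R)-pulegone
Product: 2 (6R)-pulegone oxide (2,2,6-trimethyl-1-oxaspiro[2.5]octan-4-one; both epimers at the spiro carbon)
Conditions: H2O2 (30%), NaOH, MeOH, 0 °C to rt
Reagents that add atoms: hydrogen peroxide, OO
Why: Weitz–Scheffer nucleophilic epoxidation of the enone; both epoxide epimers are carried on because the spiro centre is lost in steps 2 and 3.

Step 2
Reactants: 2 (6R)-pulegone oxide
Product: 3 (5R)-5-methyl-2-(phenylsulfanyl)cyclohexan-1-one (both C2 epimers)
Conditions: PhSNa, THF, reflux; H2O
Reagents that add atoms: sodium thiophenolate, [Na+].[S-]c1ccccc1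
Why: The thiolate opens the epoxy ketone at the α-carbon and the β-alkoxide so formed loses acetone by retro-aldol cleavage, the known degradation of pulegone oxide; the methyl stereocentre is not touched.

Step 3
Reactants: 3 (5R)-5-methyl-2-(phenylsulfanyl)cyclohexan-1-one
Product: 5 (R)-5-methylcyclohex-2-en-1-one, via sulfoxide 4 (not isolated)
Conditions: mCPBA, CH2Cl2, −78 °C; then CaCO3, toluene, 80 °C
Reagents that add atoms: none
Why: Sulfide oxidation and thermal syn-elimination of the α-sulfinyl ketone (sulfoxide elimination); elimination can only run toward C3, giving the conjugated enone.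

Step 4
Reactants: 5 (R)-5-methylcyclohex-2-en-1-one
Product: 6 (5R)-1,5-dimethylcyclohex-2-en-1-ol (both C1 epimers)
Conditions: MeLi, Et2O, −78 °C; H2O
Reagents that add atoms: methyllithium, [Li]C
Why: 1,2-Addition of methyllithium to the enone; the new carbinol centre is destroyed in step 5, so both epimers serve.

Step 5
Reactants: 6 (5R)-1,5-dimethylcyclohex-2-en-1-ol
Product: 7 (S)-3,5-dimethylcyclohex-2-en-1-one
Conditions: pyridinium chlorochromate, CH2Cl2, rt
Reagents that add atoms: pyridinium chlorochromate, [O-][Cr](=O)(=O)Cl.c1cc[nH+]cc1
Why: Oxidative 1,3-transposition of the tertiary allylic alcohol (Dauben–Babler oxidation) through a [3,3]-shift of the chromate ester; the untouched methyl stereocentre becomes (S)-C5 because the carbonyl has moved to the other side of it.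

Step 6
Reactants: 7 (S)-3,5-dimethylcyclohex-2-en-1-one
Product: 8 (S)-7,9-dimethyl-1,4-dioxaspiro[4.5]dec-6-ene
Conditions: Me3SiOCH2CH2OSiMe3, TMSOTf (cat.), CH2Cl2, −78 °C; pyridine
Reagents that add atoms: 1,2-bis(trimethylsilyloxy)ethane, C[Si](C)(C)OCCO[Si](C)(C)C
Why: Ketalisation under Noyori conditions (bis-silyl ether, silyl triflate, low temperature) keeps the double bond in conjugation, which glycol and protic acid would move to the β,γ-position.

Step 7
Reactants: 8 (S)-7,9-dimethyl-1,4-dioxaspiro[4.5]dec-6-ene; 9 bromoform
Product: 10 ethylene ketal of 7,7-dibromo-4,6-dimethylbicyclo[4.1.0]heptan-2-one with the cyclopropane cis to the C4 methyl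
Conditions: KOtBu, pentane, −20 to 0 °C
Reagents that add atoms: none
Why: Dibromocarbene [2+1] addition to the trisubstituted alkene; in the half-chair with the methyl group equatorial the pseudoaxial dioxolane oxygen covers one face, so the carbene should enter on the other, which is cis to the methyl group, and this sets C6 and C11 (the absolute sense of the cage); the minor diastereomer is removed by chromatography.

Step 8
Reactants: 10 dibromocyclopropane ketal
Product: 11 ethylene ketal of 1,5-dimethyltricyclo[4.1.0.0(2,7)]heptan-3-one (central bond C5–C11 in target numbering; C9 methyl on the side of the C5–H bridgehead)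
Conditions: MeLi, Et2O, −78 to −10 °C; aq. NaHCO3; basic alumina
Reagents that add atoms: none
Why: Bromine–lithium exchange and α-elimination give a cyclopropylidene carbenoid that inserts into the cis C10–H bond, the standard route from 7,7-dibromonorcaranes to bicyclobutanes; the ketal carbon offers no C–H on the other side and the C9–H is trans to the carbenoid, so C5 and C10 are fixed by the cis insertion.

Step 9
Reactants: 12 2-bromo-2-methylpropanoyl bromide; 13 (E)-1,2-bis(tributylstannyl)ethene
Product: 14 (E)-4-bromo-4-methyl-1-(tributylstannyl)pent-1-en-3-one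
Conditions: AlCl3, CH2Cl2, −78 °C; aq. NaHCO3
Reagents that add atoms: none
Why: Lewis-acid-promoted ipso-acylation of one vinyl–tin bond (destannylative Friedel–Crafts acylation) with retention of the (E) geometry; the β-stannyl enone formed is deactivated toward a second acylation.

Step 10
Reactants: 11 bicyclobutane ketal; 14 (E)-4-bromo-4-methyl-1-(tributylstannyl)pent-1-en-3-one
Product: 15 tricyclic enone ketal (C1=C2–C3=O cycloheptenone; C4 gem-dimethyl; C7 dioxolane; C9 methyl)
Conditions: (Bu3Sn)2 (0.1 equiv), hν (350 nm), C6H6, 30 °C; 14 (1.3 equiv) added over 6 h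
Reagents that add atoms: none
Why: Proposed new method: photolysis of hexabutylditin gives Bu3Sn•, which abstracts bromine from 14; the electrophilic tertiary α-keto radical at C4 attacks the electron-rich central σ-bond of 11 at the hydrogen-bearing bridgehead C5, the tertiary cyclobutyl radical left at C11 adds to the tin-bearing β-carbon C1 of the tethered enone, and β-scission of the C1–Sn bond releases the C1=C2 enone and Bu3Sn•, which carries the chain, so no hydrogen donor is present to reduce either radical early. The closest known reaction types are the radical chain additions of sulfonyl halides and thiols across the central bond of tricyclo[4.1.0.0(2,7)]heptanes, the stepwise radical [2σ+2π] cycloadditions of bicyclobutanes and radical vinylation by addition–fragmentation on β-stannyl enoates. The seven-membered ring is the only ring closed, by 7-endo-trig attack of C11 on C1; the polarity match (nucleophilic tertiary radical, enone β-carbon) and the lower strain of a bicyclo[4.1.1]octane against the 6-exo bicyclo[3.1.1]heptane should direct it. C5 and C11 change their substituents but their configuration is not free: the chain can span them only on the face of the old central bond, anti to the C7–C9 bridge, and C1 stays trigonal, so a cyclised product has one possible configuration. The step needs attack at C5 and not at C11, which the lower substitution of C5 and the tertiary C11 radical favour. It also needs C4 to enter C5 on the exo face, whereas sulfonyl and thiyl radicals are recorded to enter this ring system endo with inversion; in 11 the endo corridor at C5 is narrowed by the C9 methyl and the dioxolane, but exo entry is the point on which the proposal rests.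

Step 11
Reactants: 15 tricyclic enone ketal
Product: 17 β-hydroxy ketone (C1–OH; C3=O), via boronate 16 (not isolated)
Conditions: CuCl (5 mol%), (R,R)-QuinoxP* (6 mol%), NaOtBu (10 mol%), B2pin2, MeOH, THF, 0 °C to rt; then NaBO3·4H2O, THF–H2O
Reagents that add atoms: sodium perborate, [Na+].[O-]OB=O
Why: Copper-catalysed enantioselective conjugate borylation of a cyclic enone followed by stereoretentive C–B oxidation; because the cage is mirror-like at C1 the ligand alone decides the face, and any material of the enantiomeric series (from the optical purity of 1) becomes a separable diastereomer here.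

Step 12
Reactants: 17 β-hydroxy ketone
Product: 18 C1 tert-butyldimethylsilyl ether
Conditions: TBSOTf, 2,6-lutidine, CH2Cl2, −78 to 0 °C
Reagents that add atoms: tert-butyldimethylsilyl triflate, CC(C)(C)[Si](C)(C)OS(=O)(=O)C(F)(F)F
Why: Silyl triflate with a hindered pyridine base protects the β-hydroxy ketone without retro-aldol cleavage or β-elimination.

Step 13
Reactants: 18 C1 silyl ether
Product: 21 α-hydroxy ketone (C2–OH trans to C1–OTBS), via trimethylsilyl enol ether 19 (not isolated), via silyloxy ketone 20 (not isolated)
Conditions: TMSOTf, Et3N, CH2Cl2, 0 °C; mCPBA, NaHCO3, CH2Cl2, −20 °C; then citric acid, MeOH, 0 °C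
Reagents that add atoms: 3-chloroperbenzoic acid, O=C(OO)c1cccc(Cl)c1
Why: Rubottom oxidation; the ketone can enolise only toward C2 (C4 is quaternary), the peracid attacks the enol ether anti to the neighbouring C1 silyloxy group, and silyl migration gives the α-silyloxy ketone, which mild acid desilylates.

Step 14
Reactants: 21 α-hydroxy ketone
Product: 22 cis-2,3-diol
Conditions: NaBH4, MeOH, −20 °C
Reagents that add atoms: none
Why: Hydride adds to C3 anti to the vicinal C2–O bond (Felkin–Anh control in a cyclic α-hydroxy ketone), which places the new hydroxyl cis to C2–OH.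

Step 15
Reactants: 22 cis-2,3-diol
Product: 23 C2/C3 acetonide
Conditions: Me2C(OMe)2, PPTS (cat.), CH2Cl2, rt
Reagents that add atoms: 2,2-dimethoxypropane, COC(C)(C)OC
Why: Acetonide formation by acetal exchange; only the cis diol can bridge, which also checks the outcome of step 14.

Step 16
Reactants: 23 acetonide silyl ether
Product: 24 C1 alcohol
Conditions: TBAF, THF, 0 °C to rt
Reagents that add atoms: none
Why: Fluoride cleaves the silyl ether; the acetonide and the dioxolane are inert.

Step 17
Reactants: 24 C1 alcohol
Product: 25 C1 angelate
Conditions: LiN(SiMe3)2, THF, −78 °C; angelic anhydride, −78 to 0 °C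
Reagents that add atoms: angelic anhydride, C/C=C(/C)C(=O)OC(=O)/C(C)=C\C
Why: Acylation of the lithium alkoxide with the anhydride at low temperature is an established way to make angelates of hindered secondary alcohols without Z-to-E isomerisation, since neither an acyl chloride nor a nucleophilic catalyst is present.

Step 18
Reactants: 25 C1 angelate
Product: 26 diol ketone (C2–OH; C3–OH; C7=O)
Conditions: 1 M HCl, THF, 40 °C
Reagents that add atoms: water, O
Why: Acid hydrolysis of both ketals (acetonide and dioxolane); the α,β-unsaturated ester is stable to dilute aqueous acid.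

Step 19
Reactants: 26 diol ketone
Product: 29 enone diol, via tris-silyl enol ether 27 (not isolated), via bis-silyl enone 28 (not isolated)
Conditions: TMSOTf, Et3N, CH2Cl2, 0 °C; Pd(OAc)2 (1.1 equiv), MeCN, rt; then 1 M HCl, THF, 0 °C
Reagents that add atoms: none
Why: Saegusa–Ito dehydrogenation; silylation covers both hydroxyls and gives the only possible enol ether of the C7 ketone (toward C8, since C6 is a bridgehead), palladium diacetate forms the C8=C9 enone and erases the C9 stereocentre, and dilute acid frees the diol.

Step 20
Reactants: 29 enone diol
Product: 30 CNP0251293.1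
Conditions: (iPrCH2CO)2O (1.1 equiv), DMAP (cat.), pyridine, CH2Cl2, −20 °C
Reagents that add atoms: isovaleric anhydride, CC(C)CC(=O)OC(=O)CC(C)C
Why: Acylation at the less hindered C2 hydroxyl; the C3 hydroxyl is neopentyl (next to CMe2) and should react much more slowly.

## Compound list

1 | (R)-pulegone | C[C@@H]1CCC(=C(C)C)C(=O)C1 | starting material
2 | (6R)-pulegone oxide, both spiro epimers | C[C@@H]1CCC2(OC2(C)C)C(=O)C1 | intermediate
3 | (5R)-5-methyl-2-(phenylsulfanyl)cyclohexan-1-one, both C2 epimers | C[C@@H]1CCC(Sc2ccccc2)C(=O)C1 | intermediate
4 | (5R)-5-methyl-2-(phenylsulfinyl)cyclohexan-1-one (not isolated) | C[C@@H]1CCC(S(=O)c2ccccc2)C(=O)C1 | intermediate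
5 | (R)-5-methylcyclohex-2-en-1-one | C[C@@H]1CC=CC(=O)C1 | intermediate
6 | (5R)-1,5-dimethylcyclohex-2-en-1-ol, both C1 epimers | C[C@@H]1CC=CC(C)(O)C1 | intermediate
7 | (S)-3,5-dimethylcyclohex-2-en-1-one | C[C@@H]1CC(=O)C=C(C)C1 | intermediate
8 | (S)-7,9-dimethyl-1,4-dioxaspiro[4.5]dec-6-ene | C[C@@H]1CC2(OCCO2)C=C(C)C1 | intermediate
9 | bromoform | BrC(Br)Br | starting material
10 | ethylene ketal of 7,7-dibromo-4,6-dimethylbicyclo[4.1.0]heptan-2-one, cyclopropane cis to the C4 methyl | C[C@@H]1CC2(OCCO2)[C@@H]3C(Br)(Br)[C@]3(C)C1 | intermediate
11 | ethylene ketal of 1,5-dimethyltricyclo[4.1.0.0(2,7)]heptan-3-one, C5 methyl on the side of the hydrogen-bearing bridgehead | C[C@@H]1CC2(OCCO2)[C@@H]3[C@@H]4[C@H]1[C@]34C | intermediate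
12 | 2-bromo-2-methylpropanoyl bromide | CC(C)(Br)C(=O)Br | starting material
13 | (E)-1,2-bis(tributylstannyl)ethene | CCCC[Sn](CCCC)(CCCC)/C=C/[Sn](CCCC)(CCCC)CCCC | starting material
14 | (E)-4-bromo-4-methyl-1-(tributylstannyl)pent-1-en-3-one | CCCC[Sn](CCCC)(CCCC)/C=C/C(=O)C(C)(C)Br | intermediate
15 | tricyclic enone ketal (C1=C2, C3=O, C7 dioxolane) | C1=CC(=O)C(C)(C)[C@@H]2[C@H]3C4(OCCO4)C[C@@H](C)[C@@H]2[C@@]13C | intermediate
16 | C1 pinacol boronate of the C3 ketone (not isolated) | CC1(C)OB(OC1(C)C)[C@@H]2CC(=O)C(C)(C)[C@@H]3[C@H]4C5(OCCO5)C[C@@H](C)[C@@H]3[C@@]24C | intermediate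
17 | β-hydroxy ketone (C1–OH) | O[C@@H]1CC(=O)C(C)(C)[C@@H]2[C@H]3C4(OCCO4)C[C@@H](C)[C@@H]2[C@@]13C | intermediate
18 | C1 tert-butyldimethylsilyl ether | CC(C)(C)[Si](C)(C)O[C@@H]1CC(=O)C(C)(C)[C@@H]2[C@H]3C4(OCCO4)C[C@@H](C)[C@@H]2[C@@]13C | intermediate
19 | C2=C3 trimethylsilyl enol ether (not isolated) | CC(C)(C)[Si](C)(C)O[C@@H]1C=C(O[Si](C)(C)C)C(C)(C)[C@@H]2[C@H]3C4(OCCO4)C[C@@H](C)[C@@H]2[C@@]13C | intermediate
20 | C2 trimethylsilyloxy ketone (not isolated) | CC(C)(C)[Si](C)(C)O[C@@H]1[C@@H](O[Si](C)(C)C)C(=O)C(C)(C)[C@@H]2[C@H]3C4(OCCO4)C[C@@H](C)[C@@H]2[C@@]13C | intermediate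
21 | α-hydroxy ketone (C2–OH trans to C1–OTBS) | CC(C)(C)[Si](C)(C)O[C@@H]1[C@@H](O)C(=O)C(C)(C)[C@@H]2[C@H]3C4(OCCO4)C[C@@H](C)[C@@H]2[C@@]13C | intermediate
22 | cis-2,3-diol | CC(C)(C)[Si](C)(C)O[C@@H]1[C@@H](O)[C@@H](O)C(C)(C)[C@@H]2[C@H]3C4(OCCO4)C[C@@H](C)[C@@H]2[C@@]13C | intermediate
23 | C2/C3 acetonide | CC(C)(C)[Si](C)(C)O[C@@H]1[C@@H](O5)[C@@H](OC5(C)C)C(C)(C)[C@@H]2[C@H]3C4(OCCO4)C[C@@H](C)[C@@H]2[C@@]13C | intermediate
24 | C1 alcohol | O[C@@H]1[C@@H](O5)[C@@H](OC5(C)C)C(C)(C)[C@@H]2[C@H]3C4(OCCO4)C[C@@H](C)[C@@H]2[C@@]13C | intermediate
25 | C1 angelate | C/C=C(/C)C(=O)O[C@@H]1[C@@H](O5)[C@@H](OC5(C)C)C(C)(C)[C@@H]2[C@H]3C4(OCCO4)C[C@@H](C)[C@@H]2[C@@]13C | intermediate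
26 | diol ketone | C/C=C(/C)C(=O)O[C@@H]1[C@@H](O)[C@@H](O)C(C)(C)[C@@H]2[C@H]3C(=O)C[C@@H](C)[C@@H]2[C@@]13C | intermediate
27 | tris-trimethylsilyl derivative with C7=C8 enol ether (not isolated) | C/C=C(/C)C(=O)O[C@@H]1[C@@H](O[Si](C)(C)C)[C@@H](O[Si](C)(C)C)C(C)(C)[C@@H]2[C@H]3C(O[Si](C)(C)C)=C[C@@H](C)[C@@H]2[C@@]13C | intermediate
28 | bis-trimethylsilyl enone (not isolated) | C/C=C(/C)C(=O)O[C@@H]1[C@@H](O[Si](C)(C)C)[C@@H](O[Si](C)(C)C)C(C)(C)[C@@H]2[C@H]3C(=O)C=C(C)[C@@H]2[C@@]13C | intermediate
29 | enone diol | C/C=C(/C)C(=O)O[C@@H]1[C@@H](O)[C@@H](O)C(C)(C)[C@@H]2[C@H]3C(=O)C=C(C)[C@@H]2[C@@]13C | intermediate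
30 | CNP0251293.1 | C/C=C(/C)C(=O)O[C@@H]1[C@@H](OC(=O)CC(C)C)[C@@H](O)C(C)(C)[C@@H]2[C@H]3C(=O)C=C(C)[C@@H]2[C@@]13C | target

## Count and least certain steps

Total: 20 steps. Longest linear sequence: 19 steps (steps 1–8 and 10–20, from 1); step 9 is the one-step side branch.

**Step 10 (proposed new method).** The most likely failure is endo entry of the α-keto radical at C5 with inversion, the recorded course for sulfur-centred radicals on this ring system. C4 then points toward the C7–C9 bridge, the C11 radical cannot reach C1, and the chain ends in open 1,3-adducts. If the crowded endo corridor stops addition altogether, the radical is lost by disproportionation. Lesser risks are 6-exo closure at C2 and capture of the C11 radical by a second molecule of 14.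

Fallback, from 11 back to 15, with each bond made by a reaction whose stereochemical course on this ring system is established:
- Benzenesulfonyl bromide is added across the central bond under irradiation. The small sulfonyl radical enters C5 endo and bromine is delivered to C11 on the exo face, giving bromo sulfone F1.
- Keck allylation (CH2=CHCH2SnBu3, AIBN) replaces the tertiary bromide by an allyl group on the same exo face, giving allyl sulfone F2.
- The α-sulfonyl carbanion at C5 (LiN(iPr)2, THF, −78 °C) is alkylated with 2-methoxyallyl bromide on the exo face, the endo face being covered by the bridge, giving enol ether F3.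
- Ring-closing metathesis with the second-generation Grubbs catalyst joins the two exo chains to cyclic enol ether F4.
- Sodium amalgam removes the sulfonyl group; with C4 tied back, hydrogen can only take the endo position, giving F5.
- Aqueous oxalic acid unmasks the C3 ketone in saturated ketone F6.
- IBX in DMSO introduces the C1=C2 double bond (the C4=C5 direction is excluded by Bredt's rule), giving bisnor enone F7.
- Two α′-methylations (LiN(iPr)2, MeI) through monomethyl enone F8 build the gem-dimethyl group and give 15.

**Step 7.** Facial discrimination in the carbene addition may be poor or reversed, because the bias comes only from one pseudoaxial ketal oxygen. Fallback, from 7 back to 10, using a directing group instead of a blocking group: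
- Luche reduction (NaBH4, CeCl3) gives cis allylic alcohol F9.
- Bromoform, NaOH and a phase-transfer catalyst add the carbene syn to the hydroxyl, hence cis to the methyl group, giving dibromocyclopropyl alcohol F10.
- Dess–Martin oxidation gives ketone F11.
- Ethylene glycol with PPTS (no alkene is left to migrate) gives 10.

**Step 11.** Conjugate borylation may be slow at a β-carbon next to the quaternary C11, or facial induction may be low on this unusual enone. Fallback, from 15 back to 17, by epoxidation and reductive opening:
- H2O2 with a 9-amino-9-deoxy-epi-cinchona amine salt (iminium catalysis, antipode chosen as for the ligand) gives epoxy ketone F12 with the oxygen on the required face of C1.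
- Reductive opening at the α-carbon with PhSeNa (from (PhSe)2 and NaBH4, with AcOH) gives 17.

**Step 20.** Acylation may spill over to C3, or the angelate may migrate from C1 to C2 under the basic catalyst. Fallback, from 29 back to 30, by activating one oxygen rather than relying on steric difference: Bu2SnO in refluxing toluene forms stannylene acetal F13, which isovaleryl chloride at 0 °C opens at the less hindered C2 oxygen without an amine catalyst.

## Further compounds

F1 | step 10 | bromo sulfone (C5 endo phenylsulfonyl; C11 exo bromine) | C[C@@H]1CC2(OCCO2)[C@@H]3[C@H](S(=O)(=O)c4ccccc4)[C@H]1[C@@]3(C)Br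
F2 | step 10 | allyl sulfone (C11 exo allyl) | C[C@@H]1CC2(OCCO2)[C@@H]3[C@H](S(=O)(=O)c4ccccc4)[C@H]1[C@@]3(C)CC=C
F3 | step 10 | enol ether (C5 exo 2-methoxyallyl; C5 endo phenylsulfonyl) | C[C@@H]1CC2(OCCO2)[C@@H]3[C@](CC(=C)OC)(S(=O)(=O)c4ccccc4)[C@H]1[C@@]3(C)CC=C
F4 | step 10 | cyclic enol ether sulfone (C2=C3–OMe) | C1C=C(OC)C[C@]2(S(=O)(=O)c5ccccc5)[C@H]3C4(OCCO4)C[C@@H](C)[C@@H]2[C@@]13C
F5 | step 10 | cyclic enol ether (C5–H) | C1C=C(OC)C[C@@H]2[C@H]3C4(OCCO4)C[C@@H](C)[C@@H]2[C@@]13C
F6 | step 10 | saturated C3 ketone without the C4 methyl groups | C1CC(=O)C[C@@H]2[C@H]3C4(OCCO4)C[C@@H](C)[C@@H]2[C@@]13C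
F7 | step 10 | bisnor enone (C4H2) | C1=CC(=O)C[C@@H]2[C@H]3C4(OCCO4)C[C@@H](C)[C@@H]2[C@@]13C
F8 | step 10 | monomethyl enone (both C4 epimers) | C1=CC(=O)C(C)[C@@H]2[C@H]3C4(OCCO4)C[C@@H](C)[C@@H]2[C@@]13C
F9 | step 7 | cis-3,5-dimethylcyclohex-2-en-1-ol (5S; hydroxyl cis to the C5 methyl) | C[C@@H]1C[C@H](O)C=C(C)C1
F10 | step 7 | 7,7-dibromo-4,6-dimethylbicyclo[4.1.0]heptan-2-ol (hydroxyl, cyclopropane and C4 methyl all cis) | C[C@@H]1C[C@H](O)[C@@H]2C(Br)(Br)[C@]2(C)C1
F11 | step 7 | 7,7-dibromo-4,6-dimethylbicyclo[4.1.0]heptan-2-one (cyclopropane cis to the C4 methyl) | C[C@@H]1CC(=O)[C@@H]2C(Br)(Br)[C@]2(C)C1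
F12 | step 11 | C1,C2-epoxy ketone | O5[C@@H]1[C@H]5C(=O)C(C)(C)[C@@H]2[C@H]3C4(OCCO4)C[C@@H](C)[C@@H]2[C@@]13C
F13 | step 20 | C2/C3 dibutylstannylene acetal of the enone diol | C/C=C(/C)C(=O)O[C@@H]1[C@@H](O5)[C@@H](O[Sn]5(CCCC)CCCC)C(C)(C)[C@@H]2[C@H]3C(=O)C=C(C)[C@@H]2[C@@]13C
A1 | alternative 1 | tricyclic alkene (C1–OTBS; C2/C3 acetonide; C8=C9) | CC(C)(C)[Si](C)(C)O[C@@H]1[C@@H](O4)[C@@H](OC4(C)C)C(C)(C)[C@@H]2[C@H]3CC=C(C)[C@@H]2[C@@]13C
A2 | alternative 2 | tricyclic cis-diol (C1–OPMB; C7 dioxolane) | COc1ccc(CO[C@@H]5[C@@H](O)[C@@H](O)C(C)(C)[C@@H]2[C@H]3C4(OCCO4)C[C@H](C)[C@@H]2[C@@]53C)cc1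
A3 | alternative 3 | protected tricyclic enone (C1–OTBS; C2/C3 acetonide) | CC(C)(C)[Si](C)(C)O[C@@H]1[C@@H](O4)[C@@H](OC4(C)C)C(C)(C)[C@@H]2[C@H]3C(=O)C=C(C)[C@@H]2[C@@]13C
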